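## Retrosynthetic overview
1. The five phenols are freed last by hydrogenolysis of benzyl ethers. The flavone C2–C1' bond is cut to a bromoflavanone and a C2-zincated 5-benzyloxy-7-methoxychromone (Negishi coupling).
2. The strategy rests on flavanone ring A: O1 sits on C8a, the C4 carbonyl on the adjacent C4a, and the C5 oxygen flanks C4a. This is the 1,2-difunctionalisation pattern of a 3-alkoxyaryne, so ring C is cut at O1–C8a and C4–C4a to 3,5-bis(benzyloxy)benzyne and a β-hydroxy ester holding C2, C3, C4 and both aryl groups.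
3. The β-hydroxy ester comes from C-acylation of an arylacetate, then asymmetric transfer hydrogenation, which sets the future C2. C3 is left to thermodynamic (trans) control after ring closure.
4. The aryne precursor comes from 3,5-bis(benzyloxy)phenol by ortho-bromination, O-silylation, retro-Brook shift and triflation.
5. Ring order: all benzene rings are bought; flavanone ring C closes in step 8; the pyranone ring of the flavone half closes in step 10 on a separate branch; the halves are joined in step 11.

Key step: step 8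

Assumption: 13 is drawn as its anti (2R,3S) isomer, but the α-epimer composition from step 7 is not relied on because that carbon becomes the freely equilibrating C3 of the flavanone; 1, 7, 10 and 17 are taken as catalogue chemicals.

## Route

Step 1
Reactants: 1 3,5-bis(benzyloxy)phenol
Product: 2 3,5-bis(benzyloxy)-2-bromophenol
Conditions: NBS (1.0 equiv), CH2Cl2, −78 °C to 0 °C
Reagents that add atoms: N-bromosuccinimide, O=C1CCC(=O)N1Br
Why: Electrophilic aromatic bromination of this phloroglucinol-type ring needs no catalyst, one equivalent of NBS at low temperature should stop at the monobromide, and in the non-polar solvent the hydrogen-bonding free OH and its two equivalent ortho sites should steer bromine to C2 rather than to C4 between the benzyloxy groups, any C4 isomer being removed by chromatography.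

Step 2
Reactants: 2 3,5-bis(benzyloxy)-2-bromophenol
Product: 3 [3,5-bis(benzyloxy)-2-bromophenoxy]trimethylsilane
Conditions: HN(SiMe3)2, THF, 70 °C; evaporate
Reagents that add atoms: hexamethyldisilazane, C[Si](C)(C)N[Si](C)(C)C
Why: O-Silylation of the phenol with hexamethyldisilazane is driven by loss of ammonia and leaves only volatile material, so 3 can be used after evaporation.

Step 3
Reactants: 3 [3,5-bis(benzyloxy)-2-bromophenoxy]trimethylsilane
Product: 6 3,5-bis(benzyloxy)-2-(trimethylsilyl)phenyl trifluoromethanesulfonate, via aryllithium 4 (not isolated), via lithium silylphenoxide 5 (not isolated)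
Conditions: n-BuLi (1.1 equiv), THF, −78 °C; then Tf2O (1.2 equiv), −78 °C to 0 °C
Reagents that add atoms: trifluoromethanesulfonic anhydride, O=S(=O)(OS(=O)(=O)C(F)(F)F)C(F)(F)F
Why: Bromine–lithium exchange outruns benzylic deprotonation at −78 °C, aryllithium 4 takes over the neighbouring O-silyl group in a retro-Brook O-to-C shift, and phenoxide 5 is trapped by Tf2O, which is the standard sequence to ortho-silylaryl triflates.

Step 4
Reactants: 7 2-(5-bromo-2-hydroxyphenyl)acetic acid
Product: 8 methyl 2-(5-bromo-2-hydroxyphenyl)acetate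
Conditions: MeOH, H2SO4 (cat.), reflux
Reagents that add atoms: methanol, CO
Why: Fischer esterification in excess methanol, in which any benzofuranone formed by lactonisation is reopened by methanol under the same acid catalysis.

Step 5
Reactants: 8 methyl 2-(5-bromo-2-hydroxyphenyl)acetate
Product: 9 methyl 2-[2-(benzyloxy)-5-bromophenyl]acetate
Conditions: BnBr (1.1 equiv), K2CO3, acetone, reflux
Reagents that add atoms: benzyl bromide, BrCc1ccccc1
Why: Williamson ether synthesis on the phenoxide, K2CO3 being too weak a base to alkylate the arylacetate carbon.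

Step 6
Reactants: 9 methyl 2-[2-(benzyloxy)-5-bromophenyl]acetate; 10 4-(benzyloxy)benzoyl chloride
Product: 12 methyl 2-[2-(benzyloxy)-5-bromophenyl]-3-[4-(benzyloxy)phenyl]-3-oxopropanoate (racemic), via lithium enolate 11 (not isolated)
Conditions: LiN(SiMe3)2 (2.2 equiv), THF, −78 °C; then 10, −78 °C to 0 °C; aq NH4Cl
Reagents that add atoms: none
Why: Crossed Claisen-type C-acylation of a preformed lithium ester enolate by a non-enolisable aroyl chloride, in which the second equivalent of base takes up the more acidic β-keto ester as it forms and so prevents proton exchange and double acylation, the new α-centre being racemic and configurationally labile.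

Step 7
Reactants: 12 methyl 2-[2-(benzyloxy)-5-bromophenyl]-3-[4-(benzyloxy)phenyl]-3-oxopropanoate
Product: 13 methyl (2R,3S)-2-[2-(benzyloxy)-5-bromophenyl]-3-[4-(benzyloxy)phenyl]-3-hydroxypropanoate
Conditions: RuCl(p-cymene)[(S,S)-TsDPEN] (2 mol %), HCO2H–Et3N (5:2), CH2Cl2, 30 °C
Reagents that add atoms: none
Why: Noyori–Ikariya asymmetric transfer hydrogenation under dynamic kinetic resolution, in which the doubly activated α-CH racemises quickly in the amine–formic acid medium and the (S,S) catalyst, holding the ketone aryl group against its η6-arene as it does for acetophenone, delivers hydride to the face that gives the (S)-carbinol, the only centre that must be controlled here.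

Step 8
Reactants: 13 methyl (2R,3S)-2-[2-(benzyloxy)-5-bromophenyl]-3-[4-(benzyloxy)phenyl]-3-hydroxypropanoate; 6 3,5-bis(benzyloxy)-2-(trimethylsilyl)phenyl trifluoromethanesulfonate
Product: 16 (2S,3R)-5,7-bis(benzyloxy)-2-[4-(benzyloxy)phenyl]-3-[2-(benzyloxy)-5-bromophenyl]chroman-4-one, via aryne 14 (not isolated), via arylcaesium adduct 15 (not isolated)
Conditions: dry CsF (4 equiv), THF, 65 °C, 6 (1.5 equiv) added over 4 h
Reagents that add atoms: none
Why: Proposed new method: fluoride removes the silyl group of 6 with loss of triflate to give aryne 14, the fluoride-activated hydroxyl (caesium alkoxide) of 13 adds through oxygen to the aryne carbon that becomes C8a, and the arylcaesium 15 thus formed at C4a attacks the methyl ester and expels methoxide, which picks up the proton that left the hydroxyl, so no net base is produced. The closest known reaction type is the fluoride-triggered aryne annulation of ortho-hydroxyaryl esters to xanthones (O-addition, then intramolecular acylation of the aryl anion), and what is new is an aliphatic secondary β-hydroxy ester as the oxygen nucleophile. Ring C closes by 6-exo-trig acyl substitution, with O1–C8a formed first and C4–C4a second. C2 is the carbinol carbon of 13 and none of its bonds is broken, so its S configuration is carried over, whereas C3, now α to the ketone and benzylic, is under thermodynamic control and should settle trans (both aryl groups equatorial, 3R) in the fluoride medium whichever α-epimer of 13 enters. The step needs regioselectivity on the unsymmetrical aryne, and this is secured by the σ-withdrawing benzyloxy group beside one aryne carbon, which makes the remote carbon the electrophilic one and places the developing carbanion next to itself, the second benzyloxy group lying further off and opposing only weakly. It also needs acylation to outrun protonation of 15, for which THF (no acidic C–H as in MeCN), dry CsF and slow dosing of 6 are chosen.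

Step 9
Reactants: 17 1-(2,6-dihydroxy-4-methoxyphenyl)ethan-1-one
Product: 18 1-[2-(benzyloxy)-6-hydroxy-4-methoxyphenyl]ethan-1-one
Conditions: BnBr (1.0 equiv), K2CO3, acetone, reflux
Reagents that add atoms: benzyl bromide, BrCc1ccccc1
Why: Williamson mono-etherification, in which the symmetry of 17 makes both hydroxyls equivalent and the hydroxyl left after the first alkylation is held in a hydrogen bond to the ketone and reacts much more slowly.

Step 10
Reactants: 18 1-[2-(benzyloxy)-6-hydroxy-4-methoxyphenyl]ethan-1-one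
Product: 20 5-(benzyloxy)-7-methoxy-4H-chromen-4-one, via enaminone 19 (not isolated)
Conditions: Me2NCH(OMe)2, toluene, 100 °C; evaporate; then conc. HCl, CH2Cl2, 40 °C
Reagents that add atoms: N,N-dimethylformamide dimethyl acetal, COC(OC)N(C)C
Why: Condensation of the methyl ketone with the formamide acetal gives enaminone 19, and acid then triggers addition of the phenol oxygen to the β-carbon with loss of dimethylamine, the standard enaminone route to 2,3-unsubstituted chromones.

Step 11
Reactants: 20 5-(benzyloxy)-7-methoxy-4H-chromen-4-one; 16 (2S,3R)-5,7-bis(benzyloxy)-2-[4-(benzyloxy)phenyl]-3-[2-(benzyloxy)-5-bromophenyl]chroman-4-one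
Product: 22 (2S,3R)-5,7-bis(benzyloxy)-3-{2-(benzyloxy)-5-[5-(benzyloxy)-7-methoxy-4-oxo-4H-chromen-2-yl]phenyl}-2-[4-(benzyloxy)phenyl]chroman-4-one, via bis(chromon-2-yl)zinc 21 (not isolated)
Conditions: 20 (1.6 equiv), TMP2Zn·2MgCl2·2LiCl (0.9 equiv), THF, −30 °C to 0 °C; then 16 (1.0 equiv), Pd(OAc)2 (3 mol %), SPhos (6 mol %), THF, 25 °C
Reagents that add atoms: none
Why: C–H zincation followed by Negishi coupling, in which MgCl2 bound at the pyranone carbonyl blocks carbonyl-directed metalation of C3 and acidifies C2–H beside the ring oxygen, the diorganozinc 21 is too weakly basic and nucleophilic to attack the flavanone, and Pd(OAc)2/SPhos couples such reagents at room temperature with aryl bromides that carry acidic C–H groups, so the trans (2S,3R) unit should pass through unchanged.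

Step 12
Reactants: 22 (2S,3R)-5,7-bis(benzyloxy)-3-{2-(benzyloxy)-5-[5-(benzyloxy)-7-methoxy-4-oxo-4H-chromen-2-yl]phenyl}-2-[4-(benzyloxy)phenyl]chroman-4-one
Product: 23 (2S,3R)-5,7-dihydroxy-3-[2-hydroxy-5-(5-hydroxy-7-methoxy-4-oxo-4H-chromen-2-yl)phenyl]-2-(4-hydroxyphenyl)chroman-4-one (CNP0361110.2)
Conditions: H2 (1 atm), Pd/C (10 wt % Pd), THF–MeOH, 23 °C
Reagents that add atoms: none
Why: Catalytic hydrogenolysis removes all five aryl benzyl ethers under neutral conditions, which avoids the acid- or base-induced opening of ring C that could racemise C2, while the flavone C2=C3 bond, the aryl ketones and the 7-methyl ether are normally inert at atmospheric pressure.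

## Compound list
1 | 3,5-bis(benzyloxy)phenol | Oc1cc(OCc2ccccc2)cc(OCc2ccccc2)c1 | starting material
2 | 3,5-bis(benzyloxy)-2-bromophenol | Oc1cc(OCc2ccccc2)cc(OCc2ccccc2)c1Br | intermediate
3 | [3,5-bis(benzyloxy)-2-bromophenoxy]trimethylsilane | C[Si](C)(C)Oc1cc(OCc2ccccc2)cc(OCc2ccccc2)c1Br | intermediate
4 | [2,4-bis(benzyloxy)-6-(trimethylsilyloxy)phenyl]lithium | C[Si](C)(C)Oc1cc(OCc2ccccc2)cc(OCc2ccccc2)c1[Li] | intermediate
5 | lithium 3,5-bis(benzyloxy)-2-(trimethylsilyl)phenoxide | [Li+].[O-]c1cc(OCc2ccccc2)cc(OCc2ccccc2)c1[Si](C)(C)C | intermediate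
6 | 3,5-bis(benzyloxy)-2-(trimethylsilyl)phenyl trifluoromethanesulfonate | C[Si](C)(C)c1c(OCc2ccccc2)cc(OCc2ccccc2)cc1OS(=O)(=O)C(F)(F)F | intermediate
7 | 2-(5-bromo-2-hydroxyphenyl)acetic acid | OC(=O)Cc1cc(Br)ccc1O | starting material
8 | methyl 2-(5-bromo-2-hydroxyphenyl)acetate | COC(=O)Cc1cc(Br)ccc1O | intermediate
9 | methyl 2-[2-(benzyloxy)-5-bromophenyl]acetate | COC(=O)Cc1cc(Br)ccc1OCc1ccccc1 | intermediate
10 | 4-(benzyloxy)benzoyl chloride | O=C(Cl)c1ccc(OCc2ccccc2)cc1 | starting material
11 | lithium enolate of 9 | [Li+].COC([O-])=Cc1cc(Br)ccc1OCc1ccccc1 | intermediate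
12 | methyl 2-[2-(benzyloxy)-5-bromophenyl]-3-[4-(benzyloxy)phenyl]-3-oxopropanoate (racemic) | COC(=O)C(c1cc(Br)ccc1OCc1ccccc1)C(=O)c1ccc(OCc2ccccc2)cc1 | intermediate
13 | methyl (2R,3S)-2-[2-(benzyloxy)-5-bromophenyl]-3-[4-(benzyloxy)phenyl]-3-hydroxypropanoate | Brc1ccc(OCc2ccccc2)c(c1)[C@H]([C@H](O)c1ccc(OCc2ccccc2)cc1)C(=O)OC | intermediate
14 | 3,5-bis(benzyloxy)benzyne (1,2-didehydro-3,5-bis(benzyloxy)benzene) | C1#CC(OCc2ccccc2)=CC(OCc2ccccc2)=C1 | intermediate
15 | arylcaesium adduct: methyl (2R,3S)-2-[2-(benzyloxy)-5-bromophenyl]-3-[3,5-bis(benzyloxy)-2-caesiophenoxy]-3-[4-(benzyloxy)phenyl]propanoate | Brc1ccc(OCc2ccccc2)c(c1)[C@H]([C@H](Oc1cc(OCc2ccccc2)cc(OCc2ccccc2)c1[Cs])c1ccc(OCc2ccccc2)cc1)C(=O)OC | intermediate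
16 | (2S,3R)-5,7-bis(benzyloxy)-2-[4-(benzyloxy)phenyl]-3-[2-(benzyloxy)-5-bromophenyl]chroman-4-one (trans) | Brc3ccc(OCc6ccccc6)c([C@H]4C(=O)c5c(OCc6ccccc6)cc(OCc6ccccc6)cc5O[C@@H]4c4ccc(OCc6ccccc6)cc4)c3 | intermediate
17 | 1-(2,6-dihydroxy-4-methoxyphenyl)ethan-1-one | CC(=O)c1c(O)cc(OC)cc1O | starting material
18 | 1-[2-(benzyloxy)-6-hydroxy-4-methoxyphenyl]ethan-1-one | CC(=O)c1c(O)cc(OC)cc1OCc1ccccc1 | intermediate
19 | (E)-1-[2-(benzyloxy)-6-hydroxy-4-methoxyphenyl]-3-(dimethylamino)prop-2-en-1-one | CN(C)/C=C/C(=O)c1c(O)cc(OC)cc1OCc1ccccc1 | intermediate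
20 | 5-(benzyloxy)-7-methoxy-4H-chromen-4-one | COc1cc(OCc2ccccc2)c2c(=O)ccoc2c1 | intermediate
21 | bis[5-(benzyloxy)-7-methoxy-4-oxo-4H-chromen-2-yl]zinc (MgCl2/LiCl complexed) | COc1cc(OCc2ccccc2)c2c(=O)cc([Zn]c3cc(=O)c4c(OCc5ccccc5)cc(OC)cc4o3)oc2c1 | intermediate
22 | (2S,3R)-5,7-bis(benzyloxy)-3-{2-(benzyloxy)-5-[5-(benzyloxy)-7-methoxy-4-oxo-4H-chromen-2-yl]phenyl}-2-[4-(benzyloxy)phenyl]chroman-4-one | COc1cc(OCc2ccccc2)c2c(=O)cc(-c3ccc(OCc6ccccc6)c([C@H]4C(=O)c5c(OCc6ccccc6)cc(OCc6ccccc6)cc5O[C@@H]4c4ccc(OCc6ccccc6)cc4)c3)oc2c1 | intermediate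
23 | (2S,3R)-5,7-dihydroxy-3-[2-hydroxy-5-(5-hydroxy-7-methoxy-4-oxo-4H-chromen-2-yl)phenyl]-2-(4-hydroxyphenyl)chroman-4-one | COc1cc(O)c2c(=O)cc(-c3ccc(O)c([C@H]4C(=O)c5c(O)cc(O)cc5O[C@@H]4c4ccc(O)cc4)c3)oc2c1 | target

## Step count
- Total step count: 12.
- Longest linear sequence: 7 (steps 4, 5, 6, 7, 8, 11, 12).

## Steps most likely to fail

**1. Step 8 (key step).**
- The caesium alkoxide may fragment by retro-aldol cleavage and recombine, which erodes the enantiomeric purity at the carbinol.
- The aliphatic oxygen may be too poor a partner to capture the aryne.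
- The aryl anion may be protonated before it acylates, either from the medium or by an internal shift of the acidic α-hydrogen followed by β-elimination of the aryloxide.
- The enolate of the product may be arylated by excess aryne, or ring C may open reversibly.

Fallback (known chemistry; the O1–C8a bond is bought in as a phenol C–O bond): it sets out from 12 and returns at 16. Ketone 12 is reduced as in step 7 but with RuCl(p-cymene)[(R,R)-TsDPEN] to methyl (2S,3R)-2-[2-(benzyloxy)-5-bromophenyl]-3-[4-(benzyloxy)phenyl]-3-hydroxypropanoate F1. A Mitsunobu etherification with phenol 1 (PPh3, DIAD, toluene, 0 °C) inverts the carbinol to methyl (2S,3S)-2-[2-(benzyloxy)-5-bromophenyl]-3-[3,5-bis(benzyloxy)phenoxy]-3-[4-(benzyloxy)phenyl]propanoate F2. Me3SnOH (1,2-dichloroethane, 80 °C) frees, without strong base, (2S,3S)-2-[2-(benzyloxy)-5-bromophenyl]-3-[3,5-bis(benzyloxy)phenoxy]-3-[4-(benzyloxy)phenyl]propanoic acid F3. (CF3CO)2O in CH2Cl2 at 0 °C closes ring C by intramolecular Friedel–Crafts acylation at either of the two equivalent positions ortho to the ether oxygen. This gives the cis isomer (2S,3S)-5,7-bis(benzyloxy)-2-[4-(benzyloxy)phenyl]-3-[2-(benzyloxy)-5-bromophenyl]chroman-4-one F4, which catalytic Et3N equilibrates at C3 to 16.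

**2. Step 11.**
- Proton transfer from the acidic C3–H to the zinc reagent or to residual amide base may be followed by β-elimination opening of ring C, with loss of configuration at C2.
- The zincation may be incomplete or misdirected.
- Oxidative addition into the electron-rich aryl bromide may be slow.

Fallback (boron instead of zinc, chromone used as a C–H partner): it sets out from 16 and returns at 22. Miyaura borylation (PdCl2(dppf), bis(pinacolato)diboron, KOAc, dioxane, 80 °C) gives (2S,3R)-5,7-bis(benzyloxy)-2-[4-(benzyloxy)phenyl]-3-[2-(benzyloxy)-5-(4,4,5,5-tetramethyl-1,3,2-dioxaborolan-2-yl)phenyl]chroman-4-one F5. This is joined to chromone 20 by a base-free oxidative boron-Heck coupling (Pd(OAc)2, 1,10-phenanthroline, O2, DMF, 80 °C): the aryl group is delivered to chromone C2 and β-hydride elimination restores the flavone.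

**3. Step 7.**
- Hydride transfer to the hindered, electron-rich and partly enolised diaryl β-keto ester may be slow or poorly face-selective.

Fallback (auxiliary-controlled C–C bond formation instead of ketone reduction): it sets out from 9 and returns at 16.
- Saponification (LiOH, THF–H2O) gives 2-[2-(benzyloxy)-5-bromophenyl]acetic acid F6.
- Coupling with (S)-4-benzyloxazolidin-2-one (DCC, DMAP, CH2Cl2) gives (S)-4-benzyl-3-{2-[2-(benzyloxy)-5-bromophenyl]acetyl}oxazolidin-2-one F7.
- An Evans syn aldol (Bu2BOTf, Et3N, CH2Cl2, −78 °C, then 4-(benzyloxy)benzaldehyde) gives (S)-4-benzyl-3-{(2S,3S)-2-[2-(benzyloxy)-5-bromophenyl]-3-[4-(benzyloxy)phenyl]-3-hydroxypropanoyl}oxazolidin-2-one F8.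
- MeOMgBr in MeOH at 0 °C releases methyl (2S,3S)-2-[2-(benzyloxy)-5-bromophenyl]-3-[4-(benzyloxy)phenyl]-3-hydroxypropanoate F9.

F9 has the required (3S)-carbinol and differs from 13 only at the labile α-carbon. It enters step 8 in place of 13, and the C3 equilibration of that step (through the cis isomer F4) leads to 16.

## Further compounds
F1 | step 8 | methyl (2S,3R)-2-[2-(benzyloxy)-5-bromophenyl]-3-[4-(benzyloxy)phenyl]-3-hydroxypropanoate | Brc1ccc(OCc2ccccc2)c(c1)[C@@H]([C@@H](O)c1ccc(OCc2ccccc2)cc1)C(=O)OC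
F2 | step 8 | methyl (2S,3S)-2-[2-(benzyloxy)-5-bromophenyl]-3-[3,5-bis(benzyloxy)phenoxy]-3-[4-(benzyloxy)phenyl]propanoate | Brc1ccc(OCc2ccccc2)c(c1)[C@@H]([C@H](Oc1cc(OCc2ccccc2)cc(OCc2ccccc2)c1)c1ccc(OCc2ccccc2)cc1)C(=O)OC
F3 | step 8 | (2S,3S)-2-[2-(benzyloxy)-5-bromophenyl]-3-[3,5-bis(benzyloxy)phenoxy]-3-[4-(benzyloxy)phenyl]propanoic acid | Brc1ccc(OCc2ccccc2)c(c1)[C@@H]([C@H](Oc1cc(OCc2ccccc2)cc(OCc2ccccc2)c1)c1ccc(OCc2ccccc2)cc1)C(=O)O
F4 | step 8 | (2S,3S)-5,7-bis(benzyloxy)-2-[4-(benzyloxy)phenyl]-3-[2-(benzyloxy)-5-bromophenyl]chroman-4-one (cis) | Brc3ccc(OCc6ccccc6)c([C@@H]4C(=O)c5c(OCc6ccccc6)cc(OCc6ccccc6)cc5O[C@@H]4c4ccc(OCc6ccccc6)cc4)c3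
F5 | step 11 | (2S,3R)-5,7-bis(benzyloxy)-2-[4-(benzyloxy)phenyl]-3-[2-(benzyloxy)-5-(4,4,5,5-tetramethyl-1,3,2-dioxaborolan-2-yl)phenyl]chroman-4-one | CC1(C)OB(OC1(C)C)c3ccc(OCc6ccccc6)c([C@H]4C(=O)c5c(OCc6ccccc6)cc(OCc6ccccc6)cc5O[C@@H]4c4ccc(OCc6ccccc6)cc4)c3
F6 | step 7 | 2-[2-(benzyloxy)-5-bromophenyl]acetic acid | OC(=O)Cc1cc(Br)ccc1OCc1ccccc1
F7 | step 7 | (S)-4-benzyl-3-{2-[2-(benzyloxy)-5-bromophenyl]acetyl}oxazolidin-2-one | O=C(Cc1cc(Br)ccc1OCc1ccccc1)N1C(=O)OC[C@@H]1Cc1ccccc1
F8 | step 7 | (S)-4-benzyl-3-{(2S,3S)-2-[2-(benzyloxy)-5-bromophenyl]-3-[4-(benzyloxy)phenyl]-3-hydroxypropanoyl}oxazolidin-2-one | Brc1ccc(OCc2ccccc2)c(c1)[C@@H]([C@H](O)c1ccc(OCc2ccccc2)cc1)C(=O)N1C(=O)OC[C@@H]1Cc1ccccc1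
F9 | step 7 | methyl (2S,3S)-2-[2-(benzyloxy)-5-bromophenyl]-3-[4-(benzyloxy)phenyl]-3-hydroxypropanoate | Brc1ccc(OCc2ccccc2)c(c1)[C@@H]([C@H](O)c1ccc(OCc2ccccc2)cc1)C(=O)OC
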